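The vessel was a closed, stirred, isothermal flask in which the second nucleophile began as a solid beside the dissolved starting material and first nucleophile.

    starting material → intermediate (k1 = 0.00300 min⁻¹)
    first nucleophile + intermediate → target (k2 = 0.109 M⁻¹ min⁻¹)
    second nucleophile + intermediate → other capture product (k3 = 1.80 M⁻¹ min⁻¹)
    solid second nucleophile ⇌ second nucleophile, rate k4*(cs4 - [second nucleophile]) while solid is left; crystals form when [second nucleophile] > cs4 (cs4 = 0.064 M, k4 = 0.00206 min⁻¹)

starting material 0.27 M; first nucleophile 0.257 M; solid second nucleophile 0.284 M; time 8.0 h

- solid, in amounts per volume of the solution: solid second nucleophile
- at the start none of the solid second nucleophile is in solution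
- run time (flask): 8.0 h

1. how much target there is at 8.0 h, in percent of the starting material charged
2. concentration of second nucleophile in solution at 50 min, in percent of saturation
3. the change that raises the amount of target at 8.0 h, in percent of the starting material charged most ("none" if none brings more than 2 percentage points) (eta / alpha / zeta / none)
4. amount of target at 8.0 h, in percent of the starting material charged, after eta

- eta: doubling the solubility in step 4, all else as stated
- alpha: doubling the dissolution coefficient of step 4, all else as stated
- zeta: doubling the amount of first nucleophile, all else as stated

I carried one quantity through this flask: 0.0633 M, the dissolution coefficient times the solubility times the run time, which I called the dissolution ceiling, the most that the dissolution step can deliver by 8.0 h into a solution kept empty.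

In the first instants, the first step made intermediate at 8.10 × 10⁻⁴ M min⁻¹, while dissolution fed second nucleophile at 1.32 × 10⁻⁴ M min⁻¹, which is slower. The second nucleophile captures intermediate 16.5 times faster than the first nucleophile at equal concentration, its selectivity factor, so I expected it to react about as fast as it arrived.

By 50 min, the first step had slowed to 6.97 × 10⁻⁴ M min⁻¹. I set capture equal to the dissolution feed and let the first nucleophile, taken as charged, consume the remaining intermediate. That gave c(intermediate) = 0.0202 M and c(second nucleophile) = 0.00363 M, or 5.67% of saturation.

By 8.0 h, 76.3% of the starting material had been converted. The ceiling was 23.4% of the charge, so with capture at the ceiling and the remaining intermediate ignored, I reckoned 52.9% target. Doubling the solubility or the dissolution coefficient doubles the ceiling, and the same subtraction then gave 29.5%, which I treated as a low mark for eta. Doubling the first nucleophile leaves the ceiling unchanged, so the subtraction gave the same 52.9%, and against the bar of 2 percentage points this reckoning answered none.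

The forecast gave 56%, 5.8%, zeta and 43% after eta, on the ground that the second nucleophile “is fed only slowly by dissolution”. The simulation gave 53.0%, 5.34%, zeta with a gain of 6.3 points, and 40.4% after eta.

My target figure matched, my answer of none did not, and capture in this flask was not at the ceiling: at 8.00 h it held 19.7% of other capture product, or 0.0532 M, less than the ceiling, while 3.55% stood as intermediate. In the neighbouring flask with 1.1 M of starting material, the same ceiling came to 5.75% of the charge, and that flask read 5.70% of other capture product at 8.00 h. There the first nucleophile, the limiting reagent at 0.234 equiv, stood at 0%, with target at 23.4% and intermediate at 47.2%.

The constants used here come from no measurement, and the outcome is calculated.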